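**Retrosynthetic overview**
- The target is a flavonol, released at the end by hydrogenolysis of the three benzyl ethers of 22.
- The strategy rests on ring A: C5(OH), C6(H), C7(OMe) and C8(OMe) are C1(=O), C2(H), C3(OMe) and C4(OMe) of a cyclobutenone, and C4a/C8a are the C5=C6 bond of a 3-benzyloxy-4-pyranone (ring C). A thermal 4π opening/6π closure of cyclobutenone 19 forms the C4a–C5 bond, so the chelated 5-OH and the two methyl ethers differ by origin.
- 19 comes from the C6-lithiated pyranone 13 and methyl semisquarate 16 (from dimethyl squarate 14), followed by O-methylation of the carbinol.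
- 13 comes from Suzuki coupling of bromopyranone 3 (from pyromeconic acid 1) with boronic acid 12 (ring B, from 2,4-dihydroxybenzaldehyde 4).
- Ring order: ring C is bought, ring B is coupled to it, ring A is closed last.

Key step: step 13

Remark: the chromenone is numbered as a flavone (O1, C2 to C4, C4a, C5 to C8, C8a; primed locants for ring B) and the pyranone as 4H-pyran-4-one with the aryl group at C2. The carbinol carbons of 15, 18 and 19 and C4a of 21 are racemic and are all lost before the target, which has no stereocenter. Semisquarate 16 is moisture-sensitive and is used freshly prepared.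

**Route**

Step 1
Reactants: 1 pyromeconic acid (3-hydroxy-4H-pyran-4-one)
Product: 2 2-bromo-3-hydroxy-4H-pyran-4-one
Conditions: NBS, MeCN, 0 °C to rt
Reagents that add atoms: N-bromosuccinimide O=C1CCC(=O)N1Br
Why: Electrophilic bromination of the enolic 3-hydroxypyranone should occur at C2, the enol β-carbon next to the ring oxygen and ortho to the hydroxyl, as in the halogenation of kojic acid.

Step 2
Reactants: 2 2-bromo-3-hydroxy-4H-pyran-4-one
Product: 3 3-(benzyloxy)-2-bromo-4H-pyran-4-one
Conditions: BnBr, K2CO3, DMF, rt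
Reagents that add atoms: benzyl bromide BrCc1ccccc1
Why: Williamson O-alkylation of the acidic enolic hydroxyl masks the future 3-OH and removes the only acidic proton before the metalation chemistry.

Step 3
Reactants: 4 2,4-dihydroxybenzaldehyde
Product: 5 2,4-bis(benzyloxy)benzaldehyde
Conditions: BnBr (2.4 equiv), K2CO3, DMF, 60 °C
Reagents that add atoms: benzyl bromide BrCc1ccccc1
Why: Double Williamson benzylation, run warm in DMF so that the hydrogen-bonded 2-OH is alkylated as well as the 4-OH.

Step 4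
Reactants: 5 2,4-bis(benzyloxy)benzaldehyde
Product: 7 2,4-bis(benzyloxy)phenol, via aryl formate 6 (not isolated)
Conditions: mCPBA, CH2Cl2, 0 °C to rt; then K2CO3 (cat.), MeOH, rt
Reagents that add atoms: meta-chloroperoxybenzoic acid O=C(OO)c1cccc(Cl)c1
Why: Baeyer–Villiger (Dakin-type) oxidation in which the electron-rich 2,4-dialkoxyaryl group migrates in preference to hydride, followed by methanolysis of the aryl formate.

Step 5
Reactants: 7 2,4-bis(benzyloxy)phenol
Product: 8 2,4-bis(benzyloxy)-1-methoxybenzene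
Conditions: MeI, K2CO3, acetone, reflux
Reagents that add atoms: iodomethane CI
Why: Williamson methylation of the phenol fixes the methyl ether that becomes 5'-OMe.

Step 6
Reactants: 8 2,4-bis(benzyloxy)-1-methoxybenzene
Product: 9 1-bromo-2,4-bis(benzyloxy)-5-methoxybenzene
Conditions: NBS, MeCN, 0 °C
Reagents that add atoms: N-bromosuccinimide O=C1CCC(=O)N1Br
Why: Electrophilic aromatic bromination should go to the carbon para to the 2-benzyloxy and ortho to the 4-benzyloxy group, the most activated unhindered position of a 1,2,4-trialkoxybenzene.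

Step 7
Reactants: 9 1-bromo-2,4-bis(benzyloxy)-5-methoxybenzene
Product: 12 2,4-bis(benzyloxy)-5-methoxyphenylboronic acid, via aryllithium 10 (not isolated), via lithium aryltriisopropoxyborate 11 (not isolated)
Conditions: B(OiPr)3, then n-BuLi, THF/toluene, −78 °C; warm to 0 °C; 1 M HCl
Reagents that add atoms: triisopropyl borate CC(C)OB(OC(C)C)OC(C)C; water O
Why: Bromine–lithium exchange at −78 °C is faster than butyl attack on the borate or benzylic deprotonation, and the aryllithium is trapped by the borate as it forms, with hydrolysis releasing the boronic acid.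

Step 8
Reactants: 3 3-(benzyloxy)-2-bromo-4H-pyran-4-one; 12 2,4-bis(benzyloxy)-5-methoxyphenylboronic acid
Product: 13 3-(benzyloxy)-2-[2,4-bis(benzyloxy)-5-methoxyphenyl]-4H-pyran-4-one
Conditions: Pd(OAc)2 (cat.), SPhos (2-dicyclohexylphosphino-2',6'-dimethoxybiphenyl), K3PO4, toluene/H2O, 80 °C
Reagents that add atoms: none
Why: Suzuki–Miyaura coupling in which the vinylogous acyl bromide adds readily to zerovalent palladium and the bulky biaryl phosphine should let the ortho-alkoxy boronic acid couple faster than it protodeboronates.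

Step 9
Reactants: 14 dimethyl squarate
Product: 15 4-hydroxy-2,3-dimethoxycyclobut-2-en-1-one (racemic)
Conditions: LiAlH(OtBu)3, THF, −78 to −20 °C; cold 1 M HCl quench
Reagents that add atoms: none
Why: The bulky hydride should add once to a ketone carbonyl (1,2-reduction) and leave the resulting vinylogous ester carbonyl alone; the carbinol carbon forms racemic and is lost in step 10.

Step 10
Reactants: 15 4-hydroxy-2,3-dimethoxycyclobut-2-en-1-one
Product: 16 3-methoxycyclobut-3-ene-1,2-dione (methyl semisquarate)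
Conditions: conc. HCl (cat.), CH2Cl2, rt; used at once
Reagents that add atoms: none
Why: Acid ionizes the allylic hydroxyl to an alkoxy-stabilized cyclobutenyl cation, the hydroxyl returns at the distal methoxy-bearing carbon and the hemiketal loses methanol, which is the established semisquarate synthesis.

Step 11
Reactants: 13 3-(benzyloxy)-2-[2,4-bis(benzyloxy)-5-methoxyphenyl]-4H-pyran-4-one; 16 3-methoxycyclobut-3-ene-1,2-dione
Product: 18 3-(benzyloxy)-2-[2,4-bis(benzyloxy)-5-methoxyphenyl]-6-(1-hydroxy-2-methoxy-4-oxocyclobut-2-en-1-yl)-4H-pyran-4-one (racemic), via 6-lithiopyranone 17 (not isolated)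
Conditions: 2,2,6,6-tetramethylpiperidine, n-BuLi, THF, −78 °C (forms LiTMP); 13, −78 °C, 15 min; 16, THF, −78 °C; sat. aq. NH4Cl at −78 °C
Reagents that add atoms: none
Why: The C6–H next to the ring oxygen is the most acidic ring position of a pyranone blocked at C2 and C3 (as in the C2 lithiation of chromones), and the vinyllithium should add 1,2 to the ketone-like carbonyl of 16 and not to its vinylogous ester carbonyl; the quaternary carbinol forms racemic, which does not matter because it becomes sp2 C8.

Step 12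
Reactants: 18 the hydroxycyclobutenone of step 11
Product: 19 3-(benzyloxy)-2-[2,4-bis(benzyloxy)-5-methoxyphenyl]-6-(1,2-dimethoxy-4-oxocyclobut-2-en-1-yl)-4H-pyran-4-one (racemic)
Conditions: MeI (excess), Ag2O, MeCN, rt, dark
Reagents that add atoms: iodomethane CI
Why: Silver oxide-mediated O-methylation is the usual mild etherification of squarate-derived tertiary carbinols and avoids the strong base or acid that would open or rearrange the hydroxycyclobutenone.

Step 13
Reactants: 19 the 4-methoxy-4-(pyranon-6-yl)cyclobutenone of step 12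
Product: 22 3-(benzyloxy)-2-[2,4-bis(benzyloxy)-5-methoxyphenyl]-5-hydroxy-7,8-dimethoxy-4H-chromen-4-one, via dienyl ketene 20 (not isolated), via cyclohexadienone 21 (not isolated)
Conditions: p-xylene (degassed, 0.01 M), 138 °C, Ar
Reagents that add atoms: none
Why: Heating should open the cyclobutenone by conrotatory 4π cleavage of its C1–C4 bond to the dienyl ketene 20, after which the ketene carbon bonds to pyranone C5 in a thermal disrotatory 6π electrocyclization to give cyclohexadienone 21, whose C4a–H enolizes to the phenol. The closest known reaction is the Moore-type ring expansion of 4-aryl, 4-heteroaryl and 4-alkenyl 4-alkoxycyclobutenones to phenols and hydroquinone monoethers; here the 2π partner is the C5=C6 bond of a 4-pyranone, an alkenyl group of that kind. Ring A (C4a, C5, C6, C7, C8, C8a) is the only ring closed, by this 6π electrocyclization through the new C4a–C5 bond. No stereocenter results, since the racemic quaternary carbon of 19 becomes sp2 C8 and the transient sp3 C4a of 21 is erased on aromatization. The step needs the pyranonyl group to rotate inward during ring opening, which the C4 methoxy group secures by its preference for outward rotation, and it needs a single closure site, which is given because C5 is the only carbon neighbour of pyranone C6. The phenol that emerges is the 5-OH, hydrogen-bonded to the C4 carbonyl, while C7 and C8 already carry their methyl ethers and C6 its hydrogen, so no oxygen has to be differentiated later.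

Step 14
Reactants: 22 the tribenzyl flavonol of step 13
Product: 23 2-(2,4-dihydroxy-5-methoxyphenyl)-3,5-dihydroxy-7,8-dimethoxy-4H-chromen-4-one (CNP0319239.0)
Conditions: H2 (1 atm), 10% Pd/C (palladium on carbon), EtOAc/MeOH, rt
Reagents that add atoms: none
Why: Catalytic hydrogenolysis should cleave the three benzyl ethers while the aryl methyl ethers and the flavonol C2=C3 bond are left intact.

**Compound list**
1 | pyromeconic acid (3-hydroxy-4H-pyran-4-one) | O=c1ccocc1O | starting material
2 | 2-bromo-3-hydroxy-4H-pyran-4-one | O=c1ccoc(Br)c1O | intermediate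
3 | 3-(benzyloxy)-2-bromo-4H-pyran-4-one | O=c1ccoc(Br)c1OCc1ccccc1 | intermediate
4 | 2,4-dihydroxybenzaldehyde | O=Cc1ccc(O)cc1O | starting material
5 | 2,4-bis(benzyloxy)benzaldehyde | O=Cc1ccc(OCc2ccccc2)cc1OCc1ccccc1 | intermediate
6 | 2,4-bis(benzyloxy)phenyl formate | O=COc1ccc(OCc2ccccc2)cc1OCc1ccccc1 | intermediate (not isolated)
7 | 2,4-bis(benzyloxy)phenol | Oc1ccc(OCc2ccccc2)cc1OCc1ccccc1 | intermediate
8 | 2,4-bis(benzyloxy)-1-methoxybenzene | COc1ccc(OCc2ccccc2)cc1OCc1ccccc1 | intermediate
9 | 1-bromo-2,4-bis(benzyloxy)-5-methoxybenzene | COc1cc(Br)c(OCc2ccccc2)cc1OCc1ccccc1 | intermediate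
10 | [2,4-bis(benzyloxy)-5-methoxyphenyl]lithium | [Li]c1cc(OC)c(OCc2ccccc2)cc1OCc1ccccc1 | intermediate (not isolated)
11 | lithium [2,4-bis(benzyloxy)-5-methoxyphenyl]triisopropoxyborate | [Li+].CC(C)O[B-](OC(C)C)(OC(C)C)c1cc(OC)c(OCc2ccccc2)cc1OCc1ccccc1 | intermediate (not isolated)
12 | 2,4-bis(benzyloxy)-5-methoxyphenylboronic acid | COc1cc(B(O)O)c(OCc2ccccc2)cc1OCc1ccccc1 | intermediate
13 | 3-(benzyloxy)-2-[2,4-bis(benzyloxy)-5-methoxyphenyl]-4H-pyran-4-one | COc1cc(-c2occc(=O)c2OCc2ccccc2)c(OCc2ccccc2)cc1OCc1ccccc1 | intermediate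
14 | dimethyl squarate | COC1=C(OC)C(=O)C1=O | starting material
15 | 4-hydroxy-2,3-dimethoxycyclobut-2-en-1-one (racemic) | COC1=C(OC)C(O)C1=O | intermediate
16 | 3-methoxycyclobut-3-ene-1,2-dione (methyl semisquarate) | COC1=CC(=O)C1=O | intermediate
17 | {5-(benzyloxy)-6-[2,4-bis(benzyloxy)-5-methoxyphenyl]-4-oxo-4H-pyran-2-yl}lithium | [Li]c1cc(=O)c(OCc2ccccc2)c(-c2cc(OC)c(OCc3ccccc3)cc2OCc2ccccc2)o1 | intermediate (not isolated)
18 | 3-(benzyloxy)-2-[2,4-bis(benzyloxy)-5-methoxyphenyl]-6-(1-hydroxy-2-methoxy-4-oxocyclobut-2-en-1-yl)-4H-pyran-4-one (racemic) | COC1=CC(=O)C1(O)c1cc(=O)c(OCc2ccccc2)c(-c2cc(OC)c(OCc3ccccc3)cc2OCc2ccccc2)o1 | intermediate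
19 | 3-(benzyloxy)-2-[2,4-bis(benzyloxy)-5-methoxyphenyl]-6-(1,2-dimethoxy-4-oxocyclobut-2-en-1-yl)-4H-pyran-4-one (racemic) | COC1=CC(=O)C1(OC)c1cc(=O)c(OCc2ccccc2)c(-c2cc(OC)c(OCc3ccccc3)cc2OCc2ccccc2)o1 | intermediate
20 | (Z)-4-{5-(benzyloxy)-6-[2,4-bis(benzyloxy)-5-methoxyphenyl]-4-oxo-4H-pyran-2-yl}-3,4-dimethoxybuta-1,3-dien-1-one (ketene; pyranonyl cis to the ketene-bearing carbon) | O=C=C/C(OC)=C(/OC)c1cc(=O)c(OCc2ccccc2)c(-c2cc(OC)c(OCc3ccccc3)cc2OCc2ccccc2)o1 | intermediate (not isolated)
21 | 3-(benzyloxy)-2-[2,4-bis(benzyloxy)-5-methoxyphenyl]-7,8-dimethoxy-4aH-chromene-4,5-dione (racemic at C4a) | COC1=CC(=O)C2C(=O)C(OCc3ccccc3)=C(c3cc(OC)c(OCc4ccccc4)cc3OCc3ccccc3)OC2=C1OC | intermediate (not isolated)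
22 | 3-(benzyloxy)-2-[2,4-bis(benzyloxy)-5-methoxyphenyl]-5-hydroxy-7,8-dimethoxy-4H-chromen-4-one | COc1cc(-c2oc3c(OC)c(OC)cc(O)c3c(=O)c2OCc2ccccc2)c(OCc2ccccc2)cc1OCc1ccccc1 | intermediate
23 | 2-(2,4-dihydroxy-5-methoxyphenyl)-3,5-dihydroxy-7,8-dimethoxy-4H-chromen-4-one (CNP0319239.0) | COc1cc(-c2oc3c(OC)c(OC)cc(O)c3c(=O)c2O)c(O)cc1O | target

**Step count**
Total steps: 14. Longest linear sequence: 10 steps (4 → 5 → 7 → 8 → 9 → 12 → 13 → 18 → 19 → 22 → 23).

**Steps most likely to fail, with fallbacks**

Step 13. The 6π closure onto pyranone C5 may be slow, because the C5=C6 bond belongs to a cross-conjugated, partly aromatic ring, and the dienyl ketene may then decompose or oligomerize. The fallback gives up the squarate construction of ring A and sets out from 9. Bromine–lithium exchange (n-BuLi, THF, −78 °C) and formylation with DMF should give 2,4-bis(benzyloxy)-5-methoxybenzaldehyde F1. Claisen–Schmidt condensation with the known 2'-hydroxy-3',4',6'-trimethoxyacetophenone (KOH, EtOH) should give (E)-3-[2,4-bis(benzyloxy)-5-methoxyphenyl]-1-(2-hydroxy-3,4,6-trimethoxyphenyl)prop-2-en-1-one F2. Oxidative cyclization (cat. I2, DMSO, 120 °C) should give 2-[2,4-bis(benzyloxy)-5-methoxyphenyl]-5,7,8-trimethoxy-4H-chromen-4-one F3. Epoxidation of the C2=C3 bond with dimethyldioxirane and acid-promoted opening (cat. TsOH) should give 2-[2,4-bis(benzyloxy)-5-methoxyphenyl]-3-hydroxy-5,7,8-trimethoxy-4H-chromen-4-one F4. A chelating Lewis acid (MgI2 etherate, toluene, 60–80 °C) should cleave only the methyl ether peri to the C4 carbonyl and give 2-[2,4-bis(benzyloxy)-5-methoxyphenyl]-3,5-dihydroxy-7,8-dimethoxy-4H-chromen-4-one F5. Hydrogenolysis under the conditions of step 14 then returns to the route at 23.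

Step 11. The lithiated pyranone may open or decompose before it is trapped, metalation may occur at C5 or at a benzylic position, or addition to the sensitive semisquarate may be poor. The fallback replaces direct lithiation by metalation with a mild zinc base followed by halogen–metal exchange, and sets out from 13. TMP2Zn·2MgCl2·2LiCl (THF, 25 °C), which tolerates the pyranone at ambient temperature and metalates next to the ring oxygen, should give bis{5-(benzyloxy)-6-[2,4-bis(benzyloxy)-5-methoxyphenyl]-4-oxo-4H-pyran-2-yl}zinc F6. Iodine should convert it into 3-(benzyloxy)-2-[2,4-bis(benzyloxy)-5-methoxyphenyl]-6-iodo-4H-pyran-4-one F7. Iodine–magnesium exchange with i-PrMgCl·LiCl at −40 °C should give {5-(benzyloxy)-6-[2,4-bis(benzyloxy)-5-methoxyphenyl]-4-oxo-4H-pyran-2-yl}magnesium chloride F8, which adds to the ketone carbonyl of 16 and returns to the route at 18.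

Step 12. The tertiary carbinol may be lost during alkylation, by ring opening of the hydroxycyclobutenone or by elimination of methanol to a cyclobutenedione. The fallback omits the methylation and sets out from 18. Heating the free carbinol (toluene, 110 °C, Ar) should trigger the same cascade, with the hydroxyl rotating outward as the methoxy group does, to give the hydroquinone 3-(benzyloxy)-2-[2,4-bis(benzyloxy)-5-methoxyphenyl]-5,8-dihydroxy-7-methoxy-4H-chromen-4-one F9, handled under argon. One equivalent of MeI with K2CO3 in acetone should methylate the free 8-OH in preference to the hydrogen-bonded 5-OH and return to the route at 22.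

**Further compounds**
F1 | step 13 | 2,4-bis(benzyloxy)-5-methoxybenzaldehyde | COc1cc(C=O)c(OCc2ccccc2)cc1OCc1ccccc1
F2 | step 13 | (E)-3-[2,4-bis(benzyloxy)-5-methoxyphenyl]-1-(2-hydroxy-3,4,6-trimethoxyphenyl)prop-2-en-1-one | COc1cc(/C=C/C(=O)c2c(O)c(OC)c(OC)cc2OC)c(OCc2ccccc2)cc1OCc1ccccc1
F3 | step 13 | 2-[2,4-bis(benzyloxy)-5-methoxyphenyl]-5,7,8-trimethoxy-4H-chromen-4-one | COc1cc(-c2cc(=O)c3c(OC)cc(OC)c(OC)c3o2)c(OCc2ccccc2)cc1OCc1ccccc1
F4 | step 13 | 2-[2,4-bis(benzyloxy)-5-methoxyphenyl]-3-hydroxy-5,7,8-trimethoxy-4H-chromen-4-one | COc1cc(-c2oc3c(OC)c(OC)cc(OC)c3c(=O)c2O)c(OCc2ccccc2)cc1OCc1ccccc1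
F5 | step 13 | 2-[2,4-bis(benzyloxy)-5-methoxyphenyl]-3,5-dihydroxy-7,8-dimethoxy-4H-chromen-4-one | COc1cc(-c2oc3c(OC)c(OC)cc(O)c3c(=O)c2O)c(OCc2ccccc2)cc1OCc1ccccc1
F6 | step 11 | bis{5-(benzyloxy)-6-[2,4-bis(benzyloxy)-5-methoxyphenyl]-4-oxo-4H-pyran-2-yl}zinc | [Zn](c1cc(=O)c(OCc2ccccc2)c(-c2cc(OC)c(OCc3ccccc3)cc2OCc2ccccc2)o1)c1cc(=O)c(OCc2ccccc2)c(-c2cc(OC)c(OCc3ccccc3)cc2OCc2ccccc2)o1
F7 | step 11 | 3-(benzyloxy)-2-[2,4-bis(benzyloxy)-5-methoxyphenyl]-6-iodo-4H-pyran-4-one | Ic1cc(=O)c(OCc2ccccc2)c(-c2cc(OC)c(OCc3ccccc3)cc2OCc2ccccc2)o1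
F8 | step 11 | {5-(benzyloxy)-6-[2,4-bis(benzyloxy)-5-methoxyphenyl]-4-oxo-4H-pyran-2-yl}magnesium chloride | Cl[Mg]c1cc(=O)c(OCc2ccccc2)c(-c2cc(OC)c(OCc3ccccc3)cc2OCc2ccccc2)o1
F9 | step 12 | 3-(benzyloxy)-2-[2,4-bis(benzyloxy)-5-methoxyphenyl]-5,8-dihydroxy-7-methoxy-4H-chromen-4-one | COc1cc(-c2oc3c(O)c(OC)cc(O)c3c(=O)c2OCc2ccccc2)c(OCc2ccccc2)cc1OCc1ccccc1
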